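One charge of Qa was my unit, and in this flask Qb came to the same unit; the north-west run is this flask followed so far.

| setting | north-west | south | flask |
|---|---|---|---|
| Qa | 0.14 M | 0.094 M | 0.14 M |
| Qb | 0.14 M | 0.14 M | 0.140 M |
| remark | the very flask that is asked about, followed so far | run made earlier |  |
| time |  |  | 10 d |

| run | time / d | Qc / % | Qe / % | Qa / % |
|---|---|---|---|---|
| north-west | 0.625 | 80 | 36 | 11 |
| north-west | 1.67 | 88 | 40 | 4 |
| north-west | 3.00 | 89 | 42 | 6 |
| north-west | 5.00 | 88 | 37 | 7 |
| south | 0.833 | 87 | 14 | 4 |
| south | 1.67 | 81 | 6 | 0 |
| south | 4.00 | 66 | 0 | 0 |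
| south | 10.0 | 57 | 1 | 0 |

(scatter of a reading: 2 percentage points)

1. Qc and Qe together at 10 d, in percent of the Qa charged
2. concentration of Qc in solution at 10 d, in percent of saturation

- what is said of Qc includes Qe
- Qe is a solid; its amount is given per volume of the solution

I counted each unit of Qb as ending on Qa, which makes Qc, or on Qc, which removes it into the gap that the Qa and Qc readings leave open. The south run supported the second use: Qc kept falling there with Qa read at 0%. The ratio of the two uses needs no clock, since together they cannot pass the Qb charge, with Qb as limiting reagent.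

At 5.00 d the readings left Qb at 2.00% of the charge. If all of it went to Qc, the asked sum would fall to 86.0%; if all went to Qa, it would rise to 90.0%.

To tighten this I averaged from 1.67 d on: Qa 5.67%, Qc 88.3%. These put Qb at −0.333%, which a scatter of 2 percentage points cannot tell from zero. So I committed to 88.7% as the stop yield, the whole charge less twice the Qa left at the point where Qb reaches zero. Qe read 37% at 5.00 d, so I expected a saturated solution.

The forecast gave 88% and 100%, on the grounds that “Little Qb remains to consume Qc”; its 88% lies inside my bracket, a little below my stop yield.

The flask gave 88.7% and 100%.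

    Qa + Qb → Qc (k = 4.03 /M/h)
    Qb + Qc → Qd (k = 0.170 /M/h)
    Qe ⇌ Qc, rate k3*(cs3 - [Qc]) while solid is left; crystals form when [Qc] > cs3 (solubility = 0.0690 M, k = 0.639 /h)

Beside the stop yield of 88.7%, the flask held Qb at 0% and Qa at 5.6%. In a neighbour flask with Qb cut to 0.084 M, Qb also reached 0%; the same count, twice the charge less the Qb charge less twice the Qa left of 41%, gives 57.6%, and that neighbour held 57.6%. In the asked flask at 0.0664 d, Qa + Qb used Qb 27 times as fast as Qb + Qc did, with half-lives of 0.097 d against 2.6 d. By 2.00 d the first step had 99.1% of its turnover behind it, and Qd ended at 5.64%.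

(The readings were computed for an exercise.)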